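The numbers in the tables were computed with made-up constants; the scatter is artificial.

At early times L came quickly: the autumn run, with Z at 0.0532 M over Q at 0.028 M, read 8.3% of the Q charged by 0.333 min. Then it slowed. I wrote the following for whoever took over the bench.

| flask | Q | Z | remark | time |
|---|---|---|---|---|
| winter | 0.056 M | 0.0532 M | run made earlier |  |
| autumn | 0.028 M | 0.0532 M | run made earlier |  |
| noon | 0.042 M | 0.0532 M | run made earlier |  |
| red | 0.056 M (fed, over 4.80 min) | 0.0532 M | a stirred flask in which Q is dosed at a steady rate over 4.80 min without added volume, worked up at 6.0 min | 6.0 min |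
| amber | 0.056 M | 0.0532 M | one stirred flow tank at steady state, fed with the mixture as stated, mean residence time 6.0 min |  |
| blue | 0.056 M | 0.0532 M (fed, over 4.80 min) | all but Z at the start; Z goes in evenly over 4.80 min, the run ends at 6.0 min | 6.0 min |
| grey | 0.056 M | 0.0532 M | everything together in a closed stirred flask, run for 6.0 min | 6.0 min |

| run | time / min | L / % |
|---|---|---|
| winter | 1.33 | 17.5 |
| winter | 2.50 | 23.3 |
| winter | 4.00 | 27.1 |
| winter | 5.00 | 28.1 |
| winter | 6.00 | 29.9 |
| autumn | 0.333 | 8.3 |
| autumn | 0.833 | 14.9 |
| autumn | 1.50 | 21.3 |
| autumn | 2.50 | 27.6 |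
| autumn | 4.00 | 32.3 |
| noon | 0.250 | 6.6 |
| noon | 0.500 | 10.0 |
| noon | 1.00 | 15.2 |
| noon | 2.00 | 23.2 |
| noon | 4.00 | 29.2 |

(each reading ± 0.5 percentage points)

1. the set-up with the highest amount of L at the outlet or at the end, in percent of the Q put in ("none" if the first two lie within 2 percentage points) (red / amber / blue / grey / none)
2. amount of L at the outlet or at the end, in percent of the Q put in, red
3. amount of L at the outlet or at the end, in percent of the Q put in, amber
4. amount of L at the outlet or at the end, in percent of the Q put in, blue
5. amount of L at the outlet or at the end, in percent of the Q put in, grey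

- the stated concentrations are those of everything mixed, before any reaction; amounts are the same in each set-up
- the feed brings no volume worth counting
- the earlier runs were made in a closed, stirred flask

The earlier runs held Q and Z, with L growing and perhaps something unseen beside it. In autumn, where Z exceeded Q, L rose at 0.0630 min⁻¹, as a fraction of the charge, up to 2.50 min, then at 0.0313 min⁻¹, about half as fast. Running that rate against the reading down to zero gave a ceiling, s = 35.4%. I took s as the selectivity: the share of reacted Q that becomes L, a reading that carries the scatter.

Grey repeated winter, so I told my successor to expect about 29.9% L at 6.0 min, which by s meant an estimated 84.5% of the Q reacted. Leave that one-pot charge alone, I wrote. Dosing spreads one partner over 4.80 min, and on my rule any Q left unreacted costs L.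

The forecast differed: blue best at 34%, with grey 30%, amber 30% and red 12.5%, since “dosing Z keeps it low, which suppresses its second-order loss”. By s, that blue figure needed 96.0% of the Q reacted, more than s gave for winter.

The flask gave grey as best, at 29.4%, with red 25.1%, blue 25.0% and amber 22.5%.

    Q + Z → L (k = 0.0850 M⁻¹ s⁻¹)
    Q + Z → E (k = 0.00590 M⁻¹ s⁻¹)
    Q + Z → J (k = 0.140 M⁻¹ s⁻¹)

The amber tank held Q at 0.0217 M, so 61.2% had reacted, and s turns that into 21.7% beside the 22.5% found. The red flask ended with 31.8% of its Q unreacted, so 68.2% had reacted, and s makes that 24.1% beside the 25.1% found.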